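**Plan**
1. Cuts: the three O–Si bonds and the enal C=C (Wittig) are cut first, leaving a 5-formyl-2,3-dihydrobenzofuran. Its ring C is then cut at O1–C2 and C3a–C3 together, which separates ring B from ring A and its three-carbon chain.
2. Pieces: ring B is the ortho-quinone diazide of vanillin, with N2 on C3a and the carbonyl oxygen O1 on C7a (two steps from 5-nitrovanillin). Ring A is the tris-silylated (E)-5-hydroxyconiferyl alcohol (four steps from 5-hydroxyvanillin).
3. Enabling feature: O1–C7a–C3a of ring B is a masked 1,3-dipole, an electrophilic carbene carbon C3a beside a nucleophilic oxygen O1. The oxygen para to C2 on ring A makes C2 a quinone-methide-type cation, so the C3=C2 styrene bond is polarised to match that dipole.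
4. Forward order: both pieces are made in parallel. Ring C arises in the rhodium-carbene [3+2] annulation that also joins them. The formyl group is then extended by two carbons and all silyl groups are removed in one step.
5. Stereochemistry: C3 comes from the chiral dirhodium carboxylate in the C–C bond formation, C2 is set trans to it in the ring closure, and the E-enal comes from the stabilised ylide.

Key step: step 7

Assumption: the SMILES is read as the trans-(2R,3S) isomer. Rh2(S-TCPTTL)4 is taken to give this series; if the sense of induction proves opposite, the catalyst made from (R)-tert-leucine is used and nothing else changes.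

Step 1
Reactants: 1 5-nitrovanillin (4-hydroxy-3-methoxy-5-nitrobenzaldehyde)
Product: 2 5-aminovanillin (3-amino-4-hydroxy-5-methoxybenzaldehyde)
Conditions: H2 (1 atm), 5% Pd/C, EtOAc, rt, stopped after uptake of 3 equiv H2
Reagents that add atoms: none
Why: Catalytic hydrogenation of an aromatic nitro group is much faster than that of the aryl aldehyde at 1 atm, so the aniline should form with the formyl group intact.

Step 2
Reactants: 2 5-aminovanillin
Product: 3 3-diazo-5-methoxy-4-oxocyclohexa-1,5-diene-1-carbaldehyde (ortho-quinone diazide of vanillin; 2-diazonio-4-formyl-6-methoxyphenolate)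
Conditions: t-BuONO (1.2 equiv), EtOH, 0 °C, dark; passed through a short pad of basic alumina and kept as a cold 1,2-dichloroethane solution, never taken to dryness
Reagents that add atoms: tert-butyl nitrite, CC(C)(C)ON=O
Why: Diazotisation of an ortho-aminophenol (nitrosation, dehydration, loss of the phenolic proton) gives the neutral quinone diazide, which the para-formyl group stabilises.

Step 3
Reactants: 4 3,4-dihydroxy-5-methoxybenzaldehyde (5-hydroxyvanillin)
Product: 5 3,4-bis(tert-butyldimethylsilyloxy)-5-methoxybenzaldehyde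
Conditions: TBSCl (2.5 equiv), imidazole (5 equiv), DMF, 0 °C to rt
Reagents that add atoms: tert-butyldimethylsilyl chloride, CC(C)(C)[Si](C)(C)Cl
Why: Standard imidazole-promoted silylation masks both catechol hydroxyls as electron-donating, fluoride-labile ethers that survive every later step.

Step 4
Reactants: 5 3,4-bis(tert-butyldimethylsilyloxy)-5-methoxybenzaldehyde
Product: 6 ethyl (E)-3-[3,4-bis(tert-butyldimethylsilyloxy)-5-methoxyphenyl]prop-2-enoate
Conditions: Ph3P=CHCO2Et (1.2 equiv), toluene, 80 °C
Reagents that add atoms: ethyl (triphenylphosphoranylidene)acetate, CCOC(=O)C=P(c1ccccc1)(c1ccccc1)c1ccccc1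
Why: The Wittig reaction of a stabilised ylide with an aryl aldehyde is E-selective, and its neutral conditions do not touch the aryl silyl ethers.

Step 5
Reactants: 6 ethyl (E)-3-[3,4-bis(tert-butyldimethylsilyloxy)-5-methoxyphenyl]prop-2-enoate
Product: 7 (E)-3-[3,4-bis(tert-butyldimethylsilyloxy)-5-methoxyphenyl]prop-2-en-1-ol
Conditions: DIBAL-H (2.3 equiv), CH2Cl2, −78 °C; aq. Rochelle salt
Reagents that add atoms: none
Why: DIBAL-H reduces the enoate 1,2 to the allylic alcohol without touching the alkene geometry or the silyl ethers.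

Step 6
Reactants: 7 (E)-3-[3,4-bis(tert-butyldimethylsilyloxy)-5-methoxyphenyl]prop-2-en-1-ol
Product: 8 (E)-1-[3,4-bis(tert-butyldimethylsilyloxy)-5-methoxyphenyl]-3-(tert-butyldimethylsilyloxy)prop-1-ene
Conditions: TBSCl (1.2 equiv), imidazole (2.5 equiv), CH2Cl2, 0 °C to rt
Reagents that add atoms: tert-butyldimethylsilyl chloride, CC(C)(C)[Si](C)(C)Cl
Why: Silylation removes the free O–H, which would otherwise undergo carbene O–H insertion, and leaves one kind of protecting group for a single final deprotection.

Step 7
Reactants: 3 ortho-quinone diazide of vanillin; 8 tris-silylated (E)-5-hydroxyconiferyl alcohol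
Product: 11 (2R,3S)-2-[3,4-bis(tert-butyldimethylsilyloxy)-5-methoxyphenyl]-3-(tert-butyldimethylsilyloxymethyl)-7-methoxy-2,3-dihydrobenzofuran-5-carbaldehyde, via rhodium carbenoid 9 (not isolated), via phenolate-cation zwitterion 10 (not isolated)
Conditions: Rh2(S-TCPTTL)4 (dirhodium tetrakis[N-tetrachlorophthaloyl-(S)-tert-leucinate], 2 mol %), 8 (1 equiv), slow addition of 3 (1.5 equiv), 1,2-dichloroethane, 4 Å MS, 40 °C, dark
Reagents that add atoms: none
Why: Proposed new method: the divalent-rhodium dimer expels N2 from 3 to give the strongly electrophilic quinoid carbenoid 9, the CH2OTBS-bearing alkene carbon of 8 attacks its carbene carbon (the future C3a), and rhodium departs as ring B aromatises to the zwitterion 10, which collapses by O1–C2 bond formation, so both bonds arise in one operation (cyclopropanation followed by aromatisation-driven ring opening of Cloke–Wilson type would converge on the same 10). The closest known reaction type is the formal [3+2] cycloaddition of ortho-quinone diazides, diazonaphthoquinones and cyclic 2-diazo-1,3-diketones to styrenes and enol ethers under heat or Rh2(OAc)4, together with asymmetric carbene transfer by the phthalimido-tert-leucinate dirhodium family, and what is new is the enantioselective version on a monocyclic formyl-substituted diazide and a 1,2-disubstituted cinnamyl ether. The only ring closed, dihydrofuran ring C, closes 5-exo-trig, the phenolate oxygen adding to the exocyclic quinone-methide-type C2=C(aryl) unit as in the biosynthetic 8-5' coupling. C3 is fixed in the C–C bond-forming event by the chiral cavity of the four N-tetrachlorophthaloyl-(S)-tert-leucinate ligands, which leaves one face of the carbenoid open and so selects one face of the E-alkene, and it cannot be lost later because the C3a–C3 and C3–H bonds stay intact. C2 is fixed relative to C3 in the closure, which places ring A and CH2OTBS trans on the new ring to avoid eclipsing, and any cis share could still drift to trans by reversible ionisation of the benzylic C2–O1 bond. The step needs regioselectivity (carbene carbon to C3, oxygen to C2), secured by the para-silyloxy donor of ring A that localises the positive charge at C2, and chemoselectivity over Wolff rearrangement, carbene dimerisation, attack on the formyl oxygen and C–H insertion next to OTBS, secured by metal-bound carbene transfer, slow addition of 3, the far higher nucleophilicity of the trioxygenated styrene and the bulk of the silyl groups.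

Step 8
Reactants: 11 (2R,3S)-dihydrobenzofuran-5-carbaldehyde
Product: 12 (E)-3-{(2R,3S)-2-[3,4-bis(tert-butyldimethylsilyloxy)-5-methoxyphenyl]-3-(tert-butyldimethylsilyloxymethyl)-7-methoxy-2,3-dihydrobenzofuran-5-yl}prop-2-enal
Conditions: Ph3P=CHCHO (1.3 equiv), toluene, 90 °C
Reagents that add atoms: (triphenylphosphoranylidene)acetaldehyde, O=CC=P(c1ccccc1)(c1ccccc1)c1ccccc1
Why: The Wittig reaction of the formyl-stabilised ylide with an aryl aldehyde gives the E-cinnamaldehyde directly under neutral conditions that leave both stereocentres and all silyl ethers untouched.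

Step 9
Reactants: 12 tris-silylated cassyformin
Product: 13 cassyformin, (E)-3-[(2R,3S)-2-(3,4-dihydroxy-5-methoxyphenyl)-3-(hydroxymethyl)-7-methoxy-2,3-dihydrobenzofuran-5-yl]prop-2-enal
Conditions: Et3N·3HF (excess), THF/MeCN, rt, argon
Reagents that add atoms: none
Why: Fluoride-driven desilylation cleaves all three Si–O bonds, and the mildly acidic reagent keeps the catechol protonated, which guards against air oxidation and against quinone-methide opening of ring C.

**Compound list**
1 | 5-nitrovanillin | COc1cc(C=O)cc([N+](=O)[O-])c1O | starting material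
2 | 5-aminovanillin | COc1cc(C=O)cc(N)c1O | intermediate
3 | 3-diazo-5-methoxy-4-oxocyclohexa-1,5-diene-1-carbaldehyde | COC1=CC(C=O)=CC(=[N+]=[N-])C1=O | intermediate
4 | 3,4-dihydroxy-5-methoxybenzaldehyde | COc1cc(C=O)cc(O)c1O | starting material
5 | 3,4-bis(tert-butyldimethylsilyloxy)-5-methoxybenzaldehyde | COc1cc(C=O)cc(O[Si](C)(C)C(C)(C)C)c1O[Si](C)(C)C(C)(C)C | intermediate
6 | ethyl (E)-3-[3,4-bis(tert-butyldimethylsilyloxy)-5-methoxyphenyl]prop-2-enoate | CCOC(=O)/C=C/c1cc(OC)c(O[Si](C)(C)C(C)(C)C)c(O[Si](C)(C)C(C)(C)C)c1 | intermediate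
7 | (E)-3-[3,4-bis(tert-butyldimethylsilyloxy)-5-methoxyphenyl]prop-2-en-1-ol | OC/C=C/c1cc(OC)c(O[Si](C)(C)C(C)(C)C)c(O[Si](C)(C)C(C)(C)C)c1 | intermediate
8 | (E)-1-[3,4-bis(tert-butyldimethylsilyloxy)-5-methoxyphenyl]-3-(tert-butyldimethylsilyloxy)prop-1-ene | CC(C)(C)[Si](C)(C)OC/C=C/c1cc(OC)c(O[Si](C)(C)C(C)(C)C)c(O[Si](C)(C)C(C)(C)C)c1 | intermediate
9 | rhodium-bound quinoid carbene from 3 (core only; second rhodium atom and the four carboxylate ligands not drawn) | COC1=CC(C=O)=CC(=[Rh])C1=O | intermediate
10 | zwitterion: 4-formyl-6-methoxyphenolate bearing at its ortho carbon the (S)-CH(CH2OTBS) unit joined to the ring A benzylic cation | COc1cc([CH+][C@H](CO[Si](C)(C)C(C)(C)C)c2cc(C=O)cc(OC)c2[O-])cc(O[Si](C)(C)C(C)(C)C)c1O[Si](C)(C)C(C)(C)C | intermediate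
11 | (2R,3S)-2-[3,4-bis(tert-butyldimethylsilyloxy)-5-methoxyphenyl]-3-(tert-butyldimethylsilyloxymethyl)-7-methoxy-2,3-dihydrobenzofuran-5-carbaldehyde | COc1cc([C@@H]2Oc3c(OC)cc(C=O)cc3[C@H]2CO[Si](C)(C)C(C)(C)C)cc(O[Si](C)(C)C(C)(C)C)c1O[Si](C)(C)C(C)(C)C | intermediate
12 | tris-silylated cassyformin, (2R,3S), E-enal | COc1cc([C@@H]2Oc3c(OC)cc(/C=C/C=O)cc3[C@H]2CO[Si](C)(C)C(C)(C)C)cc(O[Si](C)(C)C(C)(C)C)c1O[Si](C)(C)C(C)(C)C | intermediate
13 | cassyformin, (2R,3S), E-enal | COc1cc([C@@H]2Oc3c(OC)cc(/C=C/C=O)cc3[C@H]2CO)cc(O)c1O | target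

**Total step count:** 9. **Longest linear sequence:** 7 (steps 3 to 9).

**Steps most likely to fail**

Step 7. Facial selectivity at the alkene may be poor. The carbenoid may also be diverted into Wolff rearrangement or C–H insertion beside the silyl ether, and the zwitterion may lose a proton or undergo a hydride shift. The fallback sets out from 7 and comes back at 11, building the same two bonds one after the other by known reactions.
- Alcohol 7 is treated with methyl chloroformate and pyridine to give (E)-3-[3,4-bis(tert-butyldimethylsilyloxy)-5-methoxyphenyl]allyl methyl carbonate F1.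
- Enantioselective iridium-catalysed allylic etherification follows ([Ir(cod)Cl]2, a BINOL-derived phosphoramidite bearing a bis(1-phenylethyl)amine unit, THF). The nucleophile is the sodium phenolate of commercial 5-iodovanillin. This should give the branched ether 4-{(R)-1-[3,4-bis(tert-butyldimethylsilyloxy)-5-methoxyphenyl]allyloxy}-3-iodo-5-methoxybenzaldehyde F2, which forms O1–C2 and sets C2 from the ligand.
- Aryl-radical 5-exo-trig cyclisation with nitroxide trapping (Bu3SnH, TEMPO, benzene, 70 °C) forms C3a–C3 trans to ring A through a chair-like transition state. The product is the (2R,3S)-3-[(2,2,6,6-tetramethylpiperidin-1-yl)oxymethyl]dihydrobenzofuran-5-carbaldehyde F3.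
- Zn in AcOH/THF/H2O cleaves the N–O bond to the (2R,3S)-3-(hydroxymethyl)dihydrobenzofuran-5-carbaldehyde F4.
- TBSCl and imidazole give 11.

Step 8. Olefination of the electron-rich aldehyde may be sluggish, and the enal formed may be homologated a second time. The fallback sets out from 11 and comes back at 12 through the ester oxidation level.
- Horner–Wadsworth–Emmons reaction with triethyl phosphonoacetate and NaH in THF gives the ethyl (E)-enoate F5.
- DIBAL-H at −78 °C gives the (E)-allylic alcohol F6.
- MnO2 in CH2Cl2 oxidises the allylic alcohol selectively to 12.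

Step 9. The liberated catechol may oxidise in air, and conjugate addition or opening of ring C may occur while fluoride acts on the enal-bearing compound. The fallback sets out from 11 and comes back at 13 by reversing the order of the last two events.
- Compound 11 is desilylated with Et3N·3HF at the more robust aldehyde stage to give (2R,3S)-2-(3,4-dihydroxy-5-methoxyphenyl)-3-(hydroxymethyl)-7-methoxy-2,3-dihydrobenzofuran-5-carbaldehyde F7.
- The neutral Wittig reaction with Ph3P=CHCHO (THF/toluene, 80 °C, argon), which tolerates free phenols, is then run as the last step to give 13.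

**Further compounds**
F1 | step 7 | (E)-3-[3,4-bis(tert-butyldimethylsilyloxy)-5-methoxyphenyl]allyl methyl carbonate | COC(=O)OC/C=C/c1cc(OC)c(O[Si](C)(C)C(C)(C)C)c(O[Si](C)(C)C(C)(C)C)c1
F2 | step 7 | 4-{(R)-1-[3,4-bis(tert-butyldimethylsilyloxy)-5-methoxyphenyl]allyloxy}-3-iodo-5-methoxybenzaldehyde | COc1cc([C@@H](C=C)Oc2c(OC)cc(C=O)cc2I)cc(O[Si](C)(C)C(C)(C)C)c1O[Si](C)(C)C(C)(C)C
F3 | step 7 | (2R,3S)-2-[3,4-bis(tert-butyldimethylsilyloxy)-5-methoxyphenyl]-7-methoxy-3-[(2,2,6,6-tetramethylpiperidin-1-yl)oxymethyl]-2,3-dihydrobenzofuran-5-carbaldehyde | COc1cc([C@@H]2Oc3c(OC)cc(C=O)cc3[C@H]2CON4C(C)(C)CCCC4(C)C)cc(O[Si](C)(C)C(C)(C)C)c1O[Si](C)(C)C(C)(C)C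
F4 | step 7 | (2R,3S)-2-[3,4-bis(tert-butyldimethylsilyloxy)-5-methoxyphenyl]-3-(hydroxymethyl)-7-methoxy-2,3-dihydrobenzofuran-5-carbaldehyde | COc1cc([C@@H]2Oc3c(OC)cc(C=O)cc3[C@H]2CO)cc(O[Si](C)(C)C(C)(C)C)c1O[Si](C)(C)C(C)(C)C
F5 | step 8 | ethyl (E)-3-{(2R,3S)-2-[3,4-bis(tert-butyldimethylsilyloxy)-5-methoxyphenyl]-3-(tert-butyldimethylsilyloxymethyl)-7-methoxy-2,3-dihydrobenzofuran-5-yl}prop-2-enoate | COc1cc([C@@H]2Oc3c(OC)cc(/C=C/C(=O)OCC)cc3[C@H]2CO[Si](C)(C)C(C)(C)C)cc(O[Si](C)(C)C(C)(C)C)c1O[Si](C)(C)C(C)(C)C
F6 | step 8 | (E)-3-{(2R,3S)-2-[3,4-bis(tert-butyldimethylsilyloxy)-5-methoxyphenyl]-3-(tert-butyldimethylsilyloxymethyl)-7-methoxy-2,3-dihydrobenzofuran-5-yl}prop-2-en-1-ol | COc1cc([C@@H]2Oc3c(OC)cc(/C=C/CO)cc3[C@H]2CO[Si](C)(C)C(C)(C)C)cc(O[Si](C)(C)C(C)(C)C)c1O[Si](C)(C)C(C)(C)C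
F7 | step 9 | (2R,3S)-2-(3,4-dihydroxy-5-methoxyphenyl)-3-(hydroxymethyl)-7-methoxy-2,3-dihydrobenzofuran-5-carbaldehyde | COc1cc([C@@H]2Oc3c(OC)cc(C=O)cc3[C@H]2CO)cc(O)c1O
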